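**Retrosynthetic overview**
1. The target is 2-hydroxy-3-methyl-6-nonadecyl-1,4-benzoquinone, ring numbered C1(=O), C2(OH), C3(CH3), C4(=O), C5(H), C6(nonadecyl). The last step only unmasks the C2 hydroxyl from a methyl ether (vinylogous ester hydrolysis).
2. The quinone ring is closed at the C4–C3 bond by a thermal cascade of a 4-hydroxy-4-(1-methoxyallenyl)cyclobutenone: 4π ring opening to a dienylketene, 6π electrocyclisation, tautomerisation. No oxidant is needed.
3. Enabling feature: in the 1,2,4-trioxygenated ring, the carbonyl carbon C4 (a latent ketene carbon) sits next to C3, and C3, its methyl carbon and the oxygen-bearing C2 are the three carbons of a 1-methoxyallene. C4, C5, C6 and C1 form a temporary cyclobutenone whose C4–C1 bond, absent from the target, is cleaved in the same step.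
4. The precursor is one 1,2-addition (lithiated methoxyallene) away from 3-nonadecylcyclobut-3-ene-1,2-dione. That dione comes from diisopropyl squarate and nonadecylmagnesium bromide by addition/hydrolysis, then hydride reduction/hydrolysis.
5. Ring order: the four-membered ring is bought (squarate); the six-membered quinone ring, the only ring of the target, is formed from it in step 4.

Key step: step 4

Remark on the chemistry: the target has no stereocentre and no stereogenic double bond, so it is a single achiral compound and no absolute configuration has to be set; the side chain is read as unbranched nonadecyl.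

**Route**

Step 1
Reactants: 1 1-bromononadecane; 2 diisopropyl squarate (3,4-diisopropoxycyclobut-3-ene-1,2-dione)
Product: 5 3-isopropoxy-4-nonadecylcyclobut-3-ene-1,2-dione, via nonadecylmagnesium bromide 3 (not isolated), via squarate carbinol adduct 4 (not isolated)
Conditions: Mg, THF, 45 °C; add to 2, THF, −78 °C; 1 M HCl quench; crude adduct, conc. HCl (cat.), CH2Cl2, rt
Reagents that add atoms: none
Why: Grignard 1,2-addition to one squarate carbonyl, then acid-promoted loss of isopropanol with allylic transposition, is the standard entry to 3-alkoxy-4-alkylcyclobutenediones, and the carbinol stereocentre of 4 is lost again.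

Step 2
Reactants: 5 3-isopropoxy-4-nonadecylcyclobut-3-ene-1,2-dione
Product: 7 3-nonadecylcyclobut-3-ene-1,2-dione, via hydride adduct 6 (not isolated)
Conditions: LiAlH(OtBu)3, THF, −20 °C; then conc. HCl, CH2Cl2, rt
Reagents that add atoms: none
Why: The hindered hydride should add only to the ketone-like carbonyl next to the isopropoxy-bearing carbon (the other is a deactivated vinylogous ester), and acid should then hydrolyse the vinylogous ester and dehydrate, the known reduction–hydrolysis route to monosubstituted cyclobutenediones; the carbinol stereocentre of 6 is transient.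

Step 3
Reactants: 7 3-nonadecylcyclobut-3-ene-1,2-dione; 8 methoxyallene (1-methoxypropa-1,2-diene)
Product: 10 4-hydroxy-4-(1-methoxypropa-1,2-dien-1-yl)-3-nonadecylcyclobut-2-en-1-one (racemic), via 1-lithio-1-methoxyallene 9 (not isolated)
Conditions: 8, n-BuLi, THF, −40 °C; add to 7, THF, −78 °C; sat. aq. NH4Cl, −78 °C
Reagents that add atoms: none
Why: In this organolithium 1,2-addition to a cyclobutenedione, the ring alkyl group is vinylogously conjugated with, and deactivates, the carbonyl next to the ring CH, so the lithioallene (α-attack) should add to the carbonyl next to the nonadecyl-bearing carbon; the new carbinol stereocentre forms as a racemate and is erased in step 4.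

Step 4
Reactants: 10 4-hydroxy-4-(1-methoxypropa-1,2-dien-1-yl)-3-nonadecylcyclobut-2-en-1-one
Product: 13 2-methoxy-3-methyl-6-nonadecyl-1,4-benzoquinone, via dienylketene 11 (not isolated), via o-quinone methide 12 (not isolated)
Conditions: degassed toluene (0.01 M), 110 °C, N2
Reagents that add atoms: none
Why: Heating should open the cyclobutenone by conrotatory 4π electrocyclic cleavage of the C(=O)–C(OH) bond, the donor hydroxyl rotating outward so that the allenyl group ends up cis to the ketene in dienylketene 11. A thermal disrotatory 6π electrocyclisation (ketene C=C, central C=C, and the allene C=C that carries OMe) should then join the ketene carbon to the central allene carbon, closing the six-membered ring as o-quinone methide 12; proton transfer from the enolic OH to the exocyclic CH2 gives 13, so the allene supplies the quinone oxidation level and its terminal CH2 becomes the C-methyl group. The closest known reaction type is the Moore–Liebeskind thermal ring expansion of 4-alkenyl- and 4-allenyl-4-hydroxycyclobutenones to hydroquinones, quinones and o-quinone methides. No stereocentre is formed, and the racemic carbinol centre of 10 is destroyed. The step needs outward rotation of OH (inward rotation would let the hydroxyl trap the ketene as a 2(5H)-furanone), which the strong outward preference of oxygen donors should secure, and closure onto the allene in preference to intermolecular ketene reactions, which the cis geometry and high dilution should secure; the substitution pattern is fixed by the connectivity of 10 and cannot scramble.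

Step 5
Reactants: 13 2-methoxy-3-methyl-6-nonadecyl-1,4-benzoquinone
Product: 14 capiquinone C (2-hydroxy-3-methyl-6-nonadecyl-1,4-benzoquinone)
Conditions: 70% aq. HClO4, 1,4-dioxane, rt
Reagents that add atoms: water, O
Why: A 2-methoxy-1,4-benzoquinone is a vinylogous ester, so acid-catalysed addition–elimination of water at the methoxy-bearing carbon (vinylogous ester hydrolysis) should release methanol and leave the rest of the quinone untouched.

**Compound list**
1 | 1-bromononadecane | CCCCCCCCCCCCCCCCCCCBr | starting material
2 | diisopropyl squarate (3,4-diisopropoxycyclobut-3-ene-1,2-dione) | CC(C)OC1=C(OC(C)C)C(=O)C1=O | starting material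
3 | nonadecylmagnesium bromide | CCCCCCCCCCCCCCCCCCC[Mg]Br | intermediate
4 | 4-hydroxy-2,3-diisopropoxy-4-nonadecylcyclobut-2-en-1-one (racemic) | CCCCCCCCCCCCCCCCCCCC1(O)C(OC(C)C)=C(OC(C)C)C1=O | intermediate
5 | 3-isopropoxy-4-nonadecylcyclobut-3-ene-1,2-dione | CCCCCCCCCCCCCCCCCCCC1=C(OC(C)C)C(=O)C1=O | intermediate
6 | 4-hydroxy-3-isopropoxy-2-nonadecylcyclobut-2-en-1-one (racemic) | CCCCCCCCCCCCCCCCCCCC1=C(OC(C)C)C(O)C1=O | intermediate
7 | 3-nonadecylcyclobut-3-ene-1,2-dione | CCCCCCCCCCCCCCCCCCCC1=CC(=O)C1=O | intermediate
8 | methoxyallene (1-methoxypropa-1,2-diene) | COC=C=C | starting material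
9 | 1-lithio-1-methoxyallene | [Li]C(OC)=C=C | intermediate
10 | 4-hydroxy-4-(1-methoxypropa-1,2-dien-1-yl)-3-nonadecylcyclobut-2-en-1-one (racemic) | CCCCCCCCCCCCCCCCCCCC1=CC(=O)C1(O)C(OC)=C=C | intermediate
11 | (3E)-4-hydroxy-5-methoxy-3-nonadecylhepta-1,3,5,6-tetraen-1-one (dienylketene) | CCCCCCCCCCCCCCCCCCCC(/C=C=O)=C(\O)C(OC)=C=C | intermediate
12 | 4-hydroxy-5-methoxy-6-methylidene-3-nonadecylcyclohexa-2,4-dien-1-one (o-quinone methide) | CCCCCCCCCCCCCCCCCCCC1=CC(=O)C(=C)C(OC)=C1O | intermediate
13 | 2-methoxy-3-methyl-6-nonadecyl-1,4-benzoquinone | CCCCCCCCCCCCCCCCCCCC1=CC(=O)C(C)=C(OC)C1=O | intermediate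
14 | capiquinone C (2-hydroxy-3-methyl-6-nonadecyl-1,4-benzoquinone) | CCCCCCCCCCCCCCCCCCCC1=CC(=O)C(C)=C(O)C1=O | target

**Step count**
Total steps: 5. Longest linear sequence: 5 steps (from 1 and 2 to 14).

**Steps most likely to fail, with fallbacks**

Step 3. The lithioallene may attack the carbonyl next to the ring CH, or add in conjugate fashion to the unsubstituted ring carbon; either would lead to the regioisomeric carbinol and, after step 4, to the 5-nonadecyl quinone. The fallback sets out from 6 and comes back at 10, and removes the regiochemical choice. The hydride adduct 6 is isolated instead of being hydrolysed and is silylated (TBSCl, imidazole, DMF) to 4-(tert-butyldimethylsilyloxy)-3-isopropoxy-2-nonadecylcyclobut-2-en-1-one F1. DIBAL-H reduction of the vinylogous ester carbonyl (−78 °C) should give 4-(tert-butyldimethylsilyloxy)-3-isopropoxy-2-nonadecylcyclobut-2-en-1-ol F2. Dilute aqueous acid (Stork–Danheiser transposition, before any allene is present) should convert this into 4-(tert-butyldimethylsilyloxy)-2-nonadecylcyclobut-2-en-1-one F3, whose only carbonyl is the one next to the nonadecyl-bearing carbon. Addition of 9 should then give 4-(tert-butyldimethylsilyloxy)-1-(1-methoxypropa-1,2-dien-1-yl)-2-nonadecylcyclobut-2-en-1-ol F4 (diastereomer mixture, inconsequential). TBAF should free 1-(1-methoxypropa-1,2-dien-1-yl)-2-nonadecylcyclobut-2-ene-1,4-diol F5, and oxidation of the secondary allylic alcohol (Dess–Martin periodinane, NaHCO3) should give 10.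

Step 4. The ketene or the o-quinone methide may be diverted before tautomerisation, by inward rotation of the hydroxyl with lactonisation, by intermolecular ketene reactions, or by dimerisation of the quinone methide. The fallback sets out from 3 and 2 and comes back at 14. It uses the reversed disconnection, in which the ring is closed at the C4–C5 bond, an alkoxy group directs the addition, and a hydroquinone is oxidised afterwards.
- Vinyllithium arm: 3 is acylated with N-methoxy-N-methylacetamide to henicosan-2-one F6. This is converted into henicosan-2-one 2,4,6-triisopropylbenzenesulfonylhydrazone F7 and, by Shapiro reaction (n-BuLi, TMEDA, hexane), into henicos-1-en-2-yllithium F8.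
- Dione arm: 2 and MeLi should give 4-hydroxy-2,3-diisopropoxy-4-methylcyclobut-2-en-1-one F9 and, with conc. HCl, 3-isopropoxy-4-methylcyclobut-3-ene-1,2-dione F10.
- Union and ring expansion: addition of F8 to the carbonyl next to the isopropoxy-bearing carbon of F10 should give 4-(henicos-1-en-2-yl)-4-hydroxy-3-isopropoxy-2-methylcyclobut-2-en-1-one F11. Thermolysis (p-xylene, 138 °C; 4π opening, 6π closure onto the vinyl CH2, enolisation) should give 2-isopropoxy-3-methyl-6-nonadecylbenzene-1,4-diol F12. Ag2O should oxidise this to 2-isopropoxy-3-methyl-6-nonadecyl-1,4-benzoquinone F13, and hydrolysis under the conditions of step 5 should give 14.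

Step 2. Over-reduction, or diversion of the acid-mediated hydrolysis–dehydration (ring cleavage of the sensitive monosubstituted dione in aqueous acid), may erode the supply of 7. The fallback sets out from 1 and comes back at 7, building the four-membered ring by cycloaddition instead. Alkylation of lithium acetylide–ethylenediamine complex with 1 (DMSO) should give henicos-1-yne F14. [2+2] cycloaddition with dichloroketene (Cl3CCOCl, Zn–Cu, Et2O) should give 4,4-dichloro-3-nonadecylcyclobut-2-en-1-one F15, with the alkyl group next to the CCl2 carbon. Hydrolysis of the allylic gem-dichloride (conc. H2SO4, 50 °C) should give 7.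

**Further compounds**
F1 | step 3 | 4-(tert-butyldimethylsilyloxy)-3-isopropoxy-2-nonadecylcyclobut-2-en-1-one | CCCCCCCCCCCCCCCCCCCC1=C(OC(C)C)C(O[Si](C)(C)C(C)(C)C)C1=O
F2 | step 3 | 4-(tert-butyldimethylsilyloxy)-3-isopropoxy-2-nonadecylcyclobut-2-en-1-ol | CCCCCCCCCCCCCCCCCCCC1=C(OC(C)C)C(O[Si](C)(C)C(C)(C)C)C1O
F3 | step 3 | 4-(tert-butyldimethylsilyloxy)-2-nonadecylcyclobut-2-en-1-one | CCCCCCCCCCCCCCCCCCCC1=CC(O[Si](C)(C)C(C)(C)C)C1=O
F4 | step 3 | 4-(tert-butyldimethylsilyloxy)-1-(1-methoxypropa-1,2-dien-1-yl)-2-nonadecylcyclobut-2-en-1-ol | CCCCCCCCCCCCCCCCCCCC1=CC(O[Si](C)(C)C(C)(C)C)C1(O)C(OC)=C=C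
F5 | step 3 | 1-(1-methoxypropa-1,2-dien-1-yl)-2-nonadecylcyclobut-2-ene-1,4-diol | CCCCCCCCCCCCCCCCCCCC1=CC(O)C1(O)C(OC)=C=C
F6 | step 4 | henicosan-2-one | CCCCCCCCCCCCCCCCCCCC(C)=O
F7 | step 4 | henicosan-2-one 2,4,6-triisopropylbenzenesulfonylhydrazone | CCCCCCCCCCCCCCCCCCCC(C)=NNS(=O)(=O)c1c(C(C)C)cc(C(C)C)cc1C(C)C
F8 | step 4 | henicos-1-en-2-yllithium | CCCCCCCCCCCCCCCCCCCC([Li])=C
F9 | step 4 | 4-hydroxy-2,3-diisopropoxy-4-methylcyclobut-2-en-1-one | CC1(O)C(OC(C)C)=C(OC(C)C)C1=O
F10 | step 4 | 3-isopropoxy-4-methylcyclobut-3-ene-1,2-dione | CC1=C(OC(C)C)C(=O)C1=O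
F11 | step 4 | 4-(henicos-1-en-2-yl)-4-hydroxy-3-isopropoxy-2-methylcyclobut-2-en-1-one | CCCCCCCCCCCCCCCCCCCC(=C)C1(O)C(OC(C)C)=C(C)C1=O
F12 | step 4 | 2-isopropoxy-3-methyl-6-nonadecylbenzene-1,4-diol | CCCCCCCCCCCCCCCCCCCc1cc(O)c(C)c(OC(C)C)c1O
F13 | step 4 | 2-isopropoxy-3-methyl-6-nonadecyl-1,4-benzoquinone | CCCCCCCCCCCCCCCCCCCC1=CC(=O)C(C)=C(OC(C)C)C1=O
F14 | step 2 | henicos-1-yne | CCCCCCCCCCCCCCCCCCCC#C
F15 | step 2 | 4,4-dichloro-3-nonadecylcyclobut-2-en-1-one | CCCCCCCCCCCCCCCCCCCC1=CC(=O)C1(Cl)Cl
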